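**Retrosynthetic overview**
- The C9–acetyl bond is made last: an acetyl anion equivalent adds to one carbonyl of a spiro-enedione, syn to the ring oxygen, which fixes C5 and C9 together.
- The spiro carbon comes from the key C–C bond between an α-lithiated 2,3-dihydrofuran (a masked acyl anion of the lactol carbon) and a carbonyl of 3,4-dimethylcyclobutenedione; protonation of the enol ether then drives a 1,2-acyl shift (4→5 ring expansion).
- The dihydrofuran comes from (S)-isophytol by hydroformylation and dehydration; (S)-isophytol comes from natural phytol by Sharpless epoxidation and reductive epoxide opening (sets C2; the chain centres come from phytol).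
- The cyclobutenedione comes from diisopropyl squarate and methyllithium.
- Ring order: the dihydrofuran (future oxolane) first, then the cyclopentenedione by ring expansion onto it.

Assumption: the SMILES is taken literally, so the target is the (2S,5R,9S,4'R,8'R) isomer (quaternary ether carbon S), and the natural phytol used is the pure (2E,7R,11R) isomer.

**Step 1**
Reactants: 1 natural phytol [(2E,7R,11R)-3,7,11,15-tetramethylhexadec-2-en-1-ol]
Product: 2 (2S,3S)-2,3-epoxyphytol {[(2S,3S)-3-methyl-3-[(4R,8R)-4,8,12-trimethyltridecyl]oxiran-2-yl]methanol}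
Conditions: Ti(OiPr)4 (10 mol %), L-(+)-diethyl tartrate (12 mol %), t-BuOOH (2 equiv, in decane), 4 Å MS, CH2Cl2, −20 °C
Reagents that add atoms: tert-butyl hydroperoxide, CC(C)(C)OO
Why: Sharpless asymmetric epoxidation of an E-trisubstituted allylic alcohol, in which L-(+)-tartrate directs oxygen to the face that gives the (2S,3S)-epoxide (as with geraniol), so the later C2 quaternary centre is set here under reagent control.

**Step 2**
Reactants: 2 (2S,3S)-2,3-epoxyphytol
Product: 4 (S)-isophytol [(3S,7R,11R)-3,7,11,15-tetramethylhexadec-1-en-3-ol], via epoxy iodide 3 (not isolated)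
Conditions: PPh3, I2, imidazole, THF, 0 °C; then Zn dust, AcOH, 0 °C → rt
Reagents that add atoms: none
Why: Appel-type iodination of the primary alcohol followed by zinc-mediated reductive β-elimination of the 2,3-epoxy iodide transposes the alcohol to C3 without touching the C3–O bond, so the (3S) configuration from step 1 is retained.

**Step 3**
Reactants: 4 (S)-isophytol
Product: 6 (2S)-2-methyl-2-[(4R,8R)-4,8,12-trimethyltridecyl]-2,3-dihydrofuran, via lactol 5 (not isolated)
Conditions: Rh(acac)(CO)2 (0.5 mol %), Xantphos (1 mol %), CO/H2 (1:1, 20 bar), toluene, 80 °C; then Et3N, MsCl, 0 → 60 °C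
Reagents that add atoms: carbon monoxide, [C-]#[O+]
Why: Linear-selective rhodium-catalysed hydroformylation of the vinyl group gives a γ-hydroxy aldehyde that closes to the lactol, and mesylation–elimination of the lactol gives the cyclic enol ether, with the quaternary stereocentre not involved.

**Step 4**
Reactants: 7 diisopropyl squarate [3,4-di(propan-2-yloxy)cyclobut-3-ene-1,2-dione]
Product: 9 3,4-dimethylcyclobut-3-ene-1,2-dione, via dilithium diolate 8 (not isolated)
Conditions: MeLi (2.3 equiv), THF, −78 °C; then 12 M HCl, CH2Cl2, −78 °C → rt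
Reagents that add atoms: methyllithium, [Li]C
Why: Double 1,2-addition of methyllithium to the two vinylogous-ester carbonyls followed by acid-induced double allylic carbonyl transposition (Stork–Danheiser type) with loss of two isopropanol molecules gives the dialkylcyclobutenedione, and no stereocentre is formed.

**Step 5**
Reactants: 6 (2S)-2-methyl-2-[(4R,8R)-4,8,12-trimethyltridecyl]-2,3-dihydrofuran; 9 3,4-dimethylcyclobut-3-ene-1,2-dione
Product: 12 (2S)-2,7,8-trimethyl-2-[(4R,8R)-4,8,12-trimethyltridecyl]-1-oxaspiro[4.4]non-7-ene-6,9-dione, via lithiated dihydrofuran 10 (not isolated), via hydroxycyclobutenone adduct 11 (not isolated)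
Conditions: t-BuLi (1.0 equiv), THF, −78 → 0 °C; cannulate into 9, THF, −78 °C; then (±)-camphorsulfonic acid (1.5 equiv), −78 °C → rt
Reagents that add atoms: none
Why: Proposed new method: the α-lithiated cyclic enol ether, an acyl anion equivalent of the lactol carbon, adds 1,2 to one carbonyl of 9 (as alkenyllithiums do with cyclobutenediones), and protonation of the enol ether at its β-carbon then gives an oxocarbenium ion next to the carbinol that triggers a semipinacol 1,2-shift of the acyl carbon (favoured over the ring vinyl carbon because the developing carbonyl stays conjugated with the alkene) with 4→5 ring expansion, the closest known reaction type being the acid-promoted oxonium-ion-initiated pinacolic ring expansion of 1-(dihydrofuranyl)cyclobutanols to 1-oxaspiro[4.4]nonan-6-ones together with the palladium-promoted acyl-shift ring expansion of 4-alkynyl-4-hydroxycyclobutenones; no new stereocentre arises because the spiro carbon carries two equivalent acyl arms.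

**Step 6**
Reactants: 12 (2S)-2,7,8-trimethyl-2-[(4R,8R)-4,8,12-trimethyltridecyl]-1-oxaspiro[4.4]non-7-ene-6,9-dione; 13 ethyl vinyl ether
Product: 16 alpha-tocospiro A [(2S,5R,9S)-9-acetyl-9-hydroxy-2,7,8-trimethyl-2-[(4R,8R)-4,8,12-trimethyltridecyl]-1-oxaspiro[4.4]non-7-en-6-one], via 1-ethoxyvinyllithium 14 (not isolated), via ethoxyvinyl carbinol 15 (not isolated)
Conditions: 13, t-BuLi, THF, −78 → 0 °C; then 12 (1.1 equiv of 14), −78 °C; then 1 M HCl, THF, 0 °C; silica HPLC to remove the 5,9-bis-epimer
Reagents that add atoms: water, O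
Why: 1,2-addition of the acetyl anion equivalent 1-ethoxyvinyllithium to a ketone (the tetrasubstituted alkene blocks 1,4-addition) followed by enol ether hydrolysis gives the tertiary α-ketol; attack anti to the ring CH2, i.e. syn to the ring oxygen and helped by lithium coordination to it, should place acetyl cis and hydroxyl trans to O1, while the choice between the two diastereotopic carbonyls (the one cis to the 2-methyl group is required and is slightly less hindered) is expected to be only modest, so C5 and C9 are set together here and the (5R,9S) product is separated from its (5S,9R) isomer.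

**Compound list**
1 | natural phytol, (2E,7R,11R)-3,7,11,15-tetramethylhexadec-2-en-1-ol | OC/C=C(\C)CCC[C@H](C)CCC[C@H](C)CCCC(C)C | starting material
2 | (2S,3S)-2,3-epoxyphytol, [(2S,3S)-3-methyl-3-[(4R,8R)-4,8,12-trimethyltridecyl]oxiran-2-yl]methanol | OC[C@@H]1O[C@@]1(C)CCC[C@H](C)CCC[C@H](C)CCCC(C)C | intermediate
3 | epoxy iodide, (2R,3S)-2-(iodomethyl)-3-methyl-3-[(4R,8R)-4,8,12-trimethyltridecyl]oxirane | IC[C@@H]1O[C@@]1(C)CCC[C@H](C)CCC[C@H](C)CCCC(C)C | intermediate
4 | (S)-isophytol, (3S,7R,11R)-3,7,11,15-tetramethylhexadec-1-en-3-ol | C=C[C@](O)(C)CCC[C@H](C)CCC[C@H](C)CCCC(C)C | intermediate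
5 | lactol, (5S)-5-methyl-5-[(4R,8R)-4,8,12-trimethyltridecyl]oxolan-2-ol (both anomers) | OC1CC[C@](C)(CCC[C@H](C)CCC[C@H](C)CCCC(C)C)O1 | intermediate
6 | (2S)-2-methyl-2-[(4R,8R)-4,8,12-trimethyltridecyl]-2,3-dihydrofuran | C1=CC[C@](C)(CCC[C@H](C)CCC[C@H](C)CCCC(C)C)O1 | intermediate
7 | diisopropyl squarate, 3,4-di(propan-2-yloxy)cyclobut-3-ene-1,2-dione | CC(C)OC1=C(OC(C)C)C(=O)C1=O | starting material
8 | dilithium 1,2-dimethyl-3,4-di(propan-2-yloxy)cyclobut-3-ene-1,2-diolate (cis/trans) | [Li+].[Li+].CC(C)OC1=C(OC(C)C)C(C)([O-])C1(C)[O-] | intermediate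
9 | 3,4-dimethylcyclobut-3-ene-1,2-dione | CC1=C(C)C(=O)C1=O | intermediate
10 | [(5S)-5-methyl-5-[(4R,8R)-4,8,12-trimethyltridecyl]-4,5-dihydrofuran-2-yl]lithium | [Li]C1=CC[C@](C)(CCC[C@H](C)CCC[C@H](C)CCCC(C)C)O1 | intermediate
11 | 4-hydroxy-2,3-dimethyl-4-[(5S)-5-methyl-5-[(4R,8R)-4,8,12-trimethyltridecyl]-4,5-dihydrofuran-2-yl]cyclobut-2-en-1-one (both carbinol epimers) | CC1=C(C)C(O)(C2=CC[C@](C)(CCC[C@H](C)CCC[C@H](C)CCCC(C)C)O2)C1=O | intermediate
12 | (2S)-2,7,8-trimethyl-2-[(4R,8R)-4,8,12-trimethyltridecyl]-1-oxaspiro[4.4]non-7-ene-6,9-dione | CC1=C(C)C(=O)C2(CC[C@](C)(CCC[C@H](C)CCC[C@H](C)CCCC(C)C)O2)C1=O | intermediate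
13 | ethyl vinyl ether (ethoxyethene) | C=COCC | starting material
14 | 1-ethoxyvinyllithium, (1-ethoxyethenyl)lithium | [Li]C(=C)OCC | intermediate
15 | (2S,5R,9R)-9-(1-ethoxyethenyl)-9-hydroxy-2,7,8-trimethyl-2-[(4R,8R)-4,8,12-trimethyltridecyl]-1-oxaspiro[4.4]non-7-en-6-one | CCOC(=C)[C@]1(O)C(C)=C(C)C(=O)[C@@]12CC[C@](C)(CCC[C@H](C)CCC[C@H](C)CCCC(C)C)O2 | intermediate
16 | alpha-tocospiro A, (2S,5R,9S)-9-acetyl-9-hydroxy-2,7,8-trimethyl-2-[(4R,8R)-4,8,12-trimethyltridecyl]-1-oxaspiro[4.4]non-7-en-6-one | CC(=O)[C@]1(O)C(C)=C(C)C(=O)[C@@]12CC[C@](C)(CCC[C@H](C)CCC[C@H](C)CCCC(C)C)O2 | target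

**Step count**
Total: 6 steps, each a single flask-to-isolated-product operation. Longest linear sequence: 5 steps (1, 2, 3, 5, 6); step 4 is a one-step side branch.

**Steps most likely to fail**

Step 5 (key step). Protonation of the enol ether in 11 may cause decomposition instead of the acyl shift. The fallback sets out from lactol 5 (step 3 stopped before the mesylation) and from 9, and comes back at 12. It generates the same oxocarbenium ion without Brønsted acid, from a sulfone. Lactol 5 with benzenesulfinic acid and CaCl2 in CH2Cl2 gives (5S)-5-methyl-2-(phenylsulfonyl)-5-[(4R,8R)-4,8,12-trimethyltridecyl]oxolane F1. Its α-sulfonyl carbanion (n-BuLi, THF, −78 °C), a second acyl anion equivalent of the lactol carbon, adds to 9 to give 4-hydroxy-2,3-dimethyl-4-[(5S)-5-methyl-2-(phenylsulfonyl)-5-[(4R,8R)-4,8,12-trimethyltridecyl]oxolan-2-yl]cyclobut-2-en-1-one F2. ZnBr2 in CH2Cl2, or simply warming the lithium alkoxide, expels benzenesulfinate with the same 1,2-acyl shift to give 12.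

Step 6. The basic, acid-labile ethoxyvinyl reagent may give retro-Claisen opening, γ-deprotonation or poor facial control. The fallback sets out from 12 and comes back at 16, and it changes the acetyl source to an alkyne. Ethynylmagnesium bromide premixed with anhydrous CeCl3 (THF, −78 °C), a small, weakly basic, oxygen-coordinating nucleophile, gives (2S,5R,9S)-9-ethynyl-9-hydroxy-2,7,8-trimethyl-2-[(4R,8R)-4,8,12-trimethyltridecyl]-1-oxaspiro[4.4]non-7-en-6-one F3 after HPLC. Markovnikov hydration of the terminal alkyne (Ph3PAuCl/AgOTf cat., aqueous dioxane) then gives 16. This fallback does not improve the choice between the two carbonyls, so the HPLC separation remains.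

Step 4. The second methyllithium addition to the mono-alkoxide may be sluggish, or the dialkoxide may ring-open on warming. The fallback sets out from 7 and comes back at 9, and it is stepwise with a protecting group. MeLi (1.05 equiv, −78 °C) followed by TMSCl gives 4-methyl-2,3-di(propan-2-yloxy)-4-(trimethylsilyloxy)cyclobut-2-en-1-one F4, which is isolated. A second MeLi addition to its now unhindered, non-anionic carbonyl gives 1,4-dimethyl-2,3-di(propan-2-yloxy)-4-(trimethylsilyloxy)cyclobut-2-en-1-ol F5. 12 M HCl in CH2Cl2 then effects desilylation and the double transposition to 9.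

**Further compounds**
F1 | step 5 | (5S)-5-methyl-2-(phenylsulfonyl)-5-[(4R,8R)-4,8,12-trimethyltridecyl]oxolane | O=S(=O)(c1ccccc1)C1CC[C@](C)(CCC[C@H](C)CCC[C@H](C)CCCC(C)C)O1
F2 | step 5 | 4-hydroxy-2,3-dimethyl-4-[(5S)-5-methyl-2-(phenylsulfonyl)-5-[(4R,8R)-4,8,12-trimethyltridecyl]oxolan-2-yl]cyclobut-2-en-1-one | CC1=C(C)C(O)(C2(S(=O)(=O)c3ccccc3)CC[C@](C)(CCC[C@H](C)CCC[C@H](C)CCCC(C)C)O2)C1=O
F3 | step 6 | (2S,5R,9S)-9-ethynyl-9-hydroxy-2,7,8-trimethyl-2-[(4R,8R)-4,8,12-trimethyltridecyl]-1-oxaspiro[4.4]non-7-en-6-one | C#C[C@]1(O)C(C)=C(C)C(=O)[C@@]12CC[C@](C)(CCC[C@H](C)CCC[C@H](C)CCCC(C)C)O2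
F4 | step 4 | 4-methyl-2,3-di(propan-2-yloxy)-4-(trimethylsilyloxy)cyclobut-2-en-1-one | CC(C)OC1=C(OC(C)C)C(C)(O[Si](C)(C)C)C1=O
F5 | step 4 | 1,4-dimethyl-2,3-di(propan-2-yloxy)-4-(trimethylsilyloxy)cyclobut-2-en-1-ol | CC(C)OC1=C(OC(C)C)C(C)(O[Si](C)(C)C)C1(C)O
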